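The 18-membered ring is cut at the bond between ring D (the carbon meta to the ring A–O–ring D oxygen) and the neighbouring CH2 of the two-carbon bridge to ring C. The route exploits that bridge: with its ring C benzylic carbon held as C=O, the other bridge carbon is the only enolisable carbon of an aryl methyl ketone. One photostimulated SRN1 reaction joins this enolate carbon to the iodine-bearing ring D carbon and closes the macrocycle. The precursor is an open chain of rings C, B, A and D (acetyl on ring C, iodide on ring D, methyl ethers on rings A and B), built by two SNAr etherifications and one Wittig/diimide pair.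

Key step: step 6

Ring labels: ring A is the phenol ring whose ether oxygen leads to ring D; ring B is the phenol ring whose ether oxygen leads to ring C; ring C is the para-phenylene; ring D is the meta-phenylene.
Structure check: in 11 and 14, ring A carries its bridge CH2 ortho and its OMe para to the ether oxygen, and ring B carries OMe ortho and its bridge CH2 meta to the ether oxygen, as the target requires. No compound on the route has a stereocentre.
Remark on the chemistry: the olefination in step 3 is assumed to give an E/Z mixture, carried on unseparated because both isomers give the same bibenzyl in step 4.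
Design choice: the acetyl group is introduced only in step 5, so that it never meets the ylide or the sulfonyl hydrazide.

Step 1
Reactants: 1 3-iodophenol; 2 2-fluoro-5-methoxybenzaldehyde
Product: 3 2-(3-iodophenoxy)-5-methoxybenzaldehyde
Conditions: K2CO3, DMAc, 130 °C, N2
Reagents that add atoms: none
Why: Nucleophilic aromatic substitution (SNAr): the phenoxide of 1 adds at the fluorine-bearing carbon of 2, which the ortho formyl group activates, and fluoride leaves, while the aryl iodide stays inert in the absence of a transition metal.

Step 2
Reactants: 4 3-hydroxy-4-methoxybenzyl alcohol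
Product: 5 (3-hydroxy-4-methoxybenzyl)triphenylphosphonium bromide
Conditions: PPh3·HBr, MeCN, reflux
Reagents that add atoms: triphenylphosphine hydrobromide, Br.c1ccc(cc1)P(c1ccccc1)c1ccccc1
Why: Direct phosphonium salt formation from a benzylic alcohol: HBr ionises the alcohol, helped by the para methoxy group, and PPh3 captures the benzylic carbon, with the free phenol left alone.

Step 3
Reactants: 5 (3-hydroxy-4-methoxybenzyl)triphenylphosphonium bromide; 3 2-(3-iodophenoxy)-5-methoxybenzaldehyde
Product: 8 5-{2-[2-(3-iodophenoxy)-5-methoxyphenyl]ethenyl}-2-methoxyphenol (E/Z mixture), via phenoxide ylide 6 (not isolated), via stilbene potassium phenoxide 7 (not isolated)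
Conditions: t-BuOK (2.2 equiv), THF, 0 °C; then 3, 0 °C to rt; 1 M HCl
Reagents that add atoms: none
Why: Wittig olefination with a semi-stabilised benzylic ylide: one equivalent of base is taken up by the phenol and the second forms ylide 6, which adds to the non-enolisable aldehyde 3 and collapses through the oxaphosphetane to the alkene, whose geometry is irrelevant because the double bond is reduced in step 4.

Step 4
Reactants: 8 5-{2-[2-(3-iodophenoxy)-5-methoxyphenyl]ethenyl}-2-methoxyphenol
Product: 9 5-{2-[2-(3-iodophenoxy)-5-methoxyphenyl]ethyl}-2-methoxyphenol
Conditions: TsNHNH2, NaOAc, DME/H2O, reflux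
Reagents that add atoms: none
Why: Diimide reduction: HN=NH released from the sulfonyl hydrazide delivers two hydrogens to the C=C in a concerted cyclic transition state and cannot cleave the aryl C–I bond that catalytic hydrogenation would put at risk.

Step 5
Reactants: 9 5-{2-[2-(3-iodophenoxy)-5-methoxyphenyl]ethyl}-2-methoxyphenol; 10 4-fluoroacetophenone
Product: 11 1-{4-[5-{2-[2-(3-iodophenoxy)-5-methoxyphenyl]ethyl}-2-methoxyphenoxy]phenyl}ethanone
Conditions: K2CO3, DMAc, 140 °C, N2
Reagents that add atoms: none
Why: SNAr: the phenoxide of 9 displaces the fluoride para to the acetyl group of 10, and placing this step after the olefination and the reduction keeps the methyl ketone away from the ylide and from the hydrazide.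

Step 6
Reactants: 11 1-{4-[5-{2-[2-(3-iodophenoxy)-5-methoxyphenyl]ethyl}-2-methoxyphenoxy]phenyl}ethanone
Product: 14 macrocyclic deoxybenzoin dimethyl ether (18-membered ring; C=O on ring C; new CH2 on ring D), via seco potassium enolate 12 (not isolated), via macrocyclic potassium enolate 13 (not isolated)
Conditions: t-BuOK (2.2 equiv), degassed DMSO (2 mM), hν (350 nm, Pyrex), 25 °C, Ar; then 1 M HCl under Ar
Reagents that add atoms: none
Why: Photostimulated SRN1 enolate arylation: light drives electron transfer from the enolate of 12 to its own aryl iodide, the radical anion expels iodide, the ring D sigma radical bonds to the terminal enolate carbon, and the resulting aryl ketyl radical anion passes its electron to the next molecule of 12, which carries the chain. The closest known reaction type is the light-induced coupling of aryl methyl ketone enolates with aryl iodides in DMSO, which also has ring-closing variants. The single ring closes by radical-to-enolate coupling in an 18-endo-trig mode (both enolate carbons end up in the ring), through an early transition state that asks little of the long tether. No stereocentre is formed. The step needs C-arylation at the one enolate carbon to outrun hydrogen-atom capture by the aryl radical, intermolecular coupling and base-induced aryne formation: the methyl ketone has a single enolisable site, iodide is the fastest-fragmenting halide, the 2 mM concentration slows every bimolecular path, and the radical sits meta to the ether oxygen so it cannot close onto ring A. The second equivalent of base holds the more acidic product as enolate 13, which is protonated before air is admitted.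

Step 7
Reactants: 14 macrocyclic deoxybenzoin dimethyl ether
Product: 15 dihydroptychantol A dimethyl ether
Conditions: Et3SiH, CF3CO2H, CH2Cl2, rt
Reagents that add atoms: none
Why: Ionic hydrogenation: the protonated ketone takes up hydride from the silane, the resulting carbinol ionises in CF3CO2H to a benzylic cation stabilised by the para aryloxy oxygen of ring C, and a second hydride gives the CH2 group without touching the ethers.

Step 8
Reactants: 15 dihydroptychantol A dimethyl ether
Product: 17 dihydroptychantol A, via bis(dibromoboryl) ether 16 (not isolated)
Conditions: BBr3, CH2Cl2, −78 °C to rt; then H2O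
Reagents that add atoms: none
Why: Lewis-acid ether cleavage: BBr3 binds each methoxy oxygen, bromide removes the methyl group in an SN2 step to give the borate 16, and water releases the two phenols, whereas the diaryl ether bonds cannot undergo this displacement.

Compound list
1 | 3-iodophenol | Oc1cccc(I)c1 | starting material
2 | 2-fluoro-5-methoxybenzaldehyde | COc1ccc(F)c(C=O)c1 | starting material
3 | 2-(3-iodophenoxy)-5-methoxybenzaldehyde (rings D and A joined through oxygen) | COc1ccc(Oc2cccc(I)c2)c(C=O)c1 | intermediate
4 | 3-hydroxy-4-methoxybenzyl alcohol (isovanillyl alcohol) | COc1ccc(CO)cc1O | starting material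
5 | (3-hydroxy-4-methoxybenzyl)triphenylphosphonium bromide | COc1ccc(C[P+](c2ccccc2)(c2ccccc2)c2ccccc2)cc1O.[Br-] | intermediate
6 | potassium 2-methoxy-5-[(triphenylphosphoranylidene)methyl]phenoxide (phenoxide ylide, formed in the flask, not isolated) | COc1ccc(C=P(c2ccccc2)(c2ccccc2)c2ccccc2)cc1[O-].[K+] | intermediate
7 | potassium phenoxide of 8 (E/Z mixture, formed in the flask, not isolated) | COc1ccc(C=Cc2cc(OC)ccc2Oc2cccc(I)c2)cc1[O-].[K+] | intermediate
8 | 5-{2-[2-(3-iodophenoxy)-5-methoxyphenyl]ethenyl}-2-methoxyphenol (E/Z mixture) | COc1ccc(C=Cc2cc(OC)ccc2Oc2cccc(I)c2)cc1O | intermediate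
9 | 5-{2-[2-(3-iodophenoxy)-5-methoxyphenyl]ethyl}-2-methoxyphenol | COc1ccc(CCc2cc(OC)ccc2Oc2cccc(I)c2)cc1O | intermediate
10 | 4-fluoroacetophenone | CC(=O)c1ccc(F)cc1 | starting material
11 | 1-{4-[5-{2-[2-(3-iodophenoxy)-5-methoxyphenyl]ethyl}-2-methoxyphenoxy]phenyl}ethanone (seco ketone) | CC(=O)c1ccc(cc1)Oc1cc(ccc1OC)CCc1cc(OC)ccc1Oc1cccc(I)c1 | intermediate
12 | potassium enolate of 11 (formed in the flask, not isolated) | C=C([O-])c1ccc(cc1)Oc1cc(ccc1OC)CCc1cc(OC)ccc1Oc1cccc(I)c1.[K+] | intermediate
13 | potassium enolate of 14 (formed in the flask, not isolated) | COc1ccc2c(c1)CCc1ccc(OC)c(c1)Oc1ccc(cc1)C([O-])=Cc1cccc(c1)O2.[K+] | intermediate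
14 | macrocyclic deoxybenzoin dimethyl ether (18-membered; C=O on ring C, CH2 on ring D) | COc1ccc2c(c1)CCc1ccc(OC)c(c1)Oc1ccc(cc1)C(=O)Cc1cccc(c1)O2 | intermediate
15 | dihydroptychantol A dimethyl ether | COc1ccc2c(c1)CCc1ccc(OC)c(c1)Oc1ccc(cc1)CCc1cccc(c1)O2 | intermediate
16 | bis(dibromoboryl) ether of dihydroptychantol A (formed in the flask, not isolated) | BrB(Br)Oc1ccc2c(c1)CCc1ccc(OB(Br)Br)c(c1)Oc1ccc(cc1)CCc1cccc(c1)O2 | intermediate
17 | dihydroptychantol A | Oc1ccc2c(c1)CCc1ccc(O)c(c1)Oc1ccc(cc1)CCc1cccc(c1)O2 | target

Total step count: 8.
Longest linear sequence: 7 steps (from 1 or 2 through 3, 8, 9, 11, 14 and 15 to 17; the branch from 4 through 5 is equally long).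

Steps most likely to fail

Step 6. The ring D radical may take a hydrogen atom from the solvent, or the chain may die out at high dilution, before the slow 18-membered closure occurs. Aryne formation by the excess base and intermolecular coupling are further drains. The fallback makes the same bond by a two-electron path, a palladium-catalysed intramolecular α-arylation of the ketone. It sets out from 11 and comes back at 14. Compound 11 would be added slowly to Pd2(dba)3, Xantphos and NaOt-Bu in toluene at 80 °C. Zerovalent palladium inserts into the C–I bond, the enolate binds to the resulting divalent palladium, and reductive elimination forms the CH2–ring D bond. This path makes no compound outside the list (F0).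

Step 1. The methoxy group para to fluorine feeds electron density into the ring, so the substitution may be sluggish, and the aldehyde may degrade at the temperature then needed. The fallback forms the same diaryl ether by oxidative copper-mediated O-arylation (Chan–Lam coupling) instead of SNAr. It sets out from 1 and comes back at 3. Compound 1 would be coupled with (2-formyl-4-methoxyphenyl)boronic acid F1 using Cu(OAc)2, pyridine and 4 Å molecular sieves in CH2Cl2 under air at rt. Divalent copper at room temperature does not engage the aryl iodide.

Step 3. Proton exchange with the phenol or poor solubility of the phenoxide ylide salt may stall the olefination. The fallback reverses the order of events so that no free phenol is present at the Wittig stage. It sets out from 4, uses 10 and 3, and comes back at 11, bypassing 5 to 9.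
- SNAr of 4 on 10 (K2CO3, DMAc, 130 °C; the phenoxide reacts and the benzylic alcohol does not) should give 1-{4-[5-(hydroxymethyl)-2-methoxyphenoxy]phenyl}ethanone F2.
- PPh3·HBr in refluxing MeCN should convert it into [3-(4-acetylphenoxy)-4-methoxybenzyl]triphenylphosphonium bromide F3.
- Wittig reaction with 3 under K2CO3 and 18-crown-6 in refluxing CH2Cl2, where the ylide takes the aldehyde and not the methyl ketone, should give 1-{4-[5-{2-[2-(3-iodophenoxy)-5-methoxyphenyl]ethenyl}-2-methoxyphenoxy]phenyl}ethanone F4 as an E/Z mixture.
- Diimide from dipotassium azodicarboxylate (KO2C–N=N–CO2K) and AcOH in MeOH/THF at rt, a hydrazide-free source that cannot condense with the ketone, should reduce the alkene to 11.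

Further compounds
F0 | step 6 | none | none
F1 | step 1 | (2-formyl-4-methoxyphenyl)boronic acid | COc1ccc(B(O)O)c(C=O)c1
F2 | step 3 | 1-{4-[5-(hydroxymethyl)-2-methoxyphenoxy]phenyl}ethanone | CC(=O)c1ccc(cc1)Oc1cc(CO)ccc1OC
F3 | step 3 | [3-(4-acetylphenoxy)-4-methoxybenzyl]triphenylphosphonium bromide | CC(=O)c1ccc(cc1)Oc1cc(C[P+](c2ccccc2)(c2ccccc2)c2ccccc2)ccc1OC.[Br-]
F4 | step 3 | 1-{4-[5-{2-[2-(3-iodophenoxy)-5-methoxyphenyl]ethenyl}-2-methoxyphenoxy]phenyl}ethanone (E/Z mixture) | CC(=O)c1ccc(cc1)Oc1cc(ccc1OC)C=Cc1cc(OC)ccc1Oc1cccc(I)c1
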